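(The data stem from a simulated flask for an exercise; noise was put on by code.)

**Target account.** The target in this flask is read from the runs as an intermediate: each side product holds one target and one further starting material. Target made, T, is then half the side product's percentage plus the target still standing. The quantity to carry is the target yield on reagent (a selectivity): target made per equiv of reagent added over a stretch of charge.

| flask | starting material | second substrate | reagent | free catalyst | remark | time |
|---|---|---|---|---|---|---|
| east | 0.69 M | 1 equiv | 0.60 equiv | 5 mol% | run made earlier |  |
| north | 0.69 M | 1 equiv | 0.90 equiv | 5 mol% | run made earlier |  |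
| flask | 0.69 M | 1.00 equiv | 1.20 equiv | 5 mol% |  | 8.0 h |

| run | time / h | target / % | side product / % |
|---|---|---|---|
| east | 1.50 | 4 | 67 |
| east | 3.00 | 0 | 72 |
| east | 5.00 | 0 | 77 |
| east | 6.00 | 0 | 73 |
| east | 8.00 | 0 | 76 |
| east | 10.0 | 0 | 75 |
| north | 0.833 | 5 | 61 |
| north | 1.33 | 5 | 79 |
| north | 2.00 | 5 | 88 |
| north | 4.00 | 5 | 93 |
| north | 6.00 | 1 | 96 |
| north | 10.0 | 0 | 98 |

(each reading ± 2 percentage points)

- target at 8.0 h, in percent of the starting material charged
- side product at 8.0 h, in percent of the starting material charged

**What counts.** Time counts little: the east side product reads between 72% and 77% from 3.00 h to 10.0 h, and the north one moves from 96% to 98% after 6.00 h. The other charges are equal in all three recipes, so the runs cannot rate them. The yield of the last stretch matters: where target and side product hold the whole charge, target standing is 2T minus the charge. Keeping the yield of the stretch from east to north, 0.383, gives target near 21.0%, while a yield of nil gives north's 0%.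

**The number.** East gives 0.625 over its charge, and the stretch from east to north gives 0.383, which is lower. Falling by the same ratio, the next stretch yields 0.235. My reckoning is therefore T = 56.1%, target 12.2% and side product 87.8%.

**The forecast.** It says target 1% and side product 97%, holding that “reagent is in clear excess”. On target it stands below my reckoning.

**The flask.** It gives target 9.16% and side product 90.8%.

    starting material + target → side product (k = 0.210 M⁻¹ min⁻¹)
    reagent + catalyst intermediate A → free catalyst + target (k = 1.06 M⁻¹ min⁻¹)
    reagent + catalyst intermediate B → free catalyst + second product (k = 1.79 M⁻¹ min⁻¹)
    second substrate + free catalyst ⇌ catalyst intermediate B (K = 0.540 M⁻¹, k = 316 M⁻¹ min⁻¹)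
    starting material + free catalyst ⇌ catalyst intermediate A (K = 2.90 M⁻¹, k = 4.06 M⁻¹ min⁻¹)

**What happened.** By 1.60 h the step from starting material and free catalyst to catalyst intermediate A had 97% of its turnover behind it, while reagent with catalyst intermediate B had 71% behind it. That second path ran on to 8.00 h, when reagent stood at 0.767% of its charge and target at 9.16%. The flask's last stretch yielded 0.186. The neighbour charged with 0.300 equiv of reagent reached side product 42.1% and target 0%, a yield of 0.702, above east's.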